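**Plan**

1. Rings: A is the 3,5-dihydroxyphenoxy cap; B carries A on C1; C links B to E; E is the second 1,2,3-tri(aryloxy) ring; D, F and G are the 3-aryl-2,4,6-trihydroxyphenoxy flanks; H, J and K are their pendant 2,4,6-trihydroxyphenyl rings.
2. Enabling feature: C2 and C6 of ring B carry rings C and D, and C2 and C6 of ring E carry rings F and G. All four are 2,6-dioxygenated 4-oxyphenoxy groups, so each core is a masked symmetric 2,6-bis(aryloxy)arene whose C1 can be a directing carboxamide carbon.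
3. Cuts, in retrosynthetic order: the 22 O–CH3 and 2 O–benzyl bonds; the C1(E)–O bond to ring C; the C1(B)–O bond to ring A; the biaryl bonds D–H, F–J and G–K; last the C2–O and C6–O bonds of rings B and E, both cores coming from one 2,6-bis(aryloxy)benzamide.
4. Forward: a 4-methoxybenzamide is aryloxylated at both ortho C–H bonds. For the B half one benzyl is removed, that flank is brominated, methylated and arylated (ring D), the amide carbon becomes iodide and then the ring A ether, and the second benzyl is removed to free ring C. For the E half both flanks are brominated and arylated (rings F and G) and the amide carbon becomes iodide.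
5. The halves are joined by a copper-catalysed ether synthesis between the ring C phenol and C1 of ring E; hydrogenolysis and BBr3 then free all 24 hydroxyls. No ring is formed anywhere; the ten benzene rings come from four bought arenes.
6. Stereochemistry: the target has no stereocentre, and the three biaryl axes are not stereogenic because rings H, J and K are symmetric, so nothing needs control.

Key step: step 4

Remark: flank rings are numbered from the carbon bound to the core oxygen (C1), so the benzyloxy group sits on C4 and the pendant ring goes to C3; (2,4,6-trimethoxyphenyl)boronic acid and 3,5-dimethoxyphenol are taken as bought.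

**Route**

Step 1
Reactants: 1 4-methoxybenzoyl chloride; 2 8-aminoquinoline
Product: 3 4-methoxy-N-(quinolin-8-yl)benzamide
Conditions: Et3N, CH2Cl2, 0 °C to rt
Reagents that add atoms: none
Why: Schotten–Baumann-type N-acylation of the aromatic amine by the acid chloride installs the bidentate aminoquinoline auxiliary in one operation.

Step 2
Reactants: 4 2,6-dimethoxy-1,4-benzoquinone
Product: 5 2,6-dimethoxybenzene-1,4-diol
Conditions: Na2S2O4, EtOAc–H2O, rt
Reagents that add atoms: none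
Why: Dithionite reduction of a benzoquinone to its hydroquinone is fast and leaves the methyl ethers untouched.

Step 3
Reactants: 5 2,6-dimethoxybenzene-1,4-diol
Product: 6 4-(benzyloxy)-2,6-dimethoxyphenol
Conditions: BnBr (1.0 equiv), K2CO3, DMF, 0 °C to rt, N2
Reagents that add atoms: benzyl bromide, BrCc1ccccc1
Why: Williamson etherification with one equivalent of halide should take the C4 hydroxyl, which is unhindered and the more acidic one (meta to two methoxy groups), while the hydroxyl between the two methoxy groups stays free.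

Step 4
Reactants: 3 4-methoxy-N-(quinolin-8-yl)benzamide; 6 4-(benzyloxy)-2,6-dimethoxyphenol
Product: 8 2,6-bis[4-(benzyloxy)-2,6-dimethoxyphenoxy]-4-methoxy-N-(quinolin-8-yl)benzamide, via monoaryl ether 7 (not isolated)
Conditions: (CuOH)2CO3 (cat.), K2CO3, DMF, air, 110 °C; 6 (3 equiv)
Reagents that add atoms: none
Why: The amidate nitrogen and the quinoline nitrogen of 3 hold divalent copper in a five-membered N,N-chelate next to an ortho C–H bond, which is cleaved by carbonate-assisted cupration. Oxidation to a trivalent aryl copper phenoxide and C–O reductive elimination give monoether 7 and monovalent copper, which air returns to the divalent state; rotation about the aryl–carbonyl bond then presents the second ortho C–H bond and the cycle repeats to give 8. The closest known reaction type is the copper-catalysed, aminoquinoline-directed ortho C–H etherification of benzamides with phenols, which gives diethers when both ortho positions are open. No ring is closed and no stereocentre is formed. The step needs twofold, ortho-only substitution and survival of an oxidisable phenol: the chelate reaches only C2 and C6, and in 6 the benzyloxy group blocks the para position and the methoxy groups block both ortho positions, so oxidative C–C coupling of the phenol has no open site, while the excess of 6 offsets the slow ligation of a di-ortho-substituted phenoxide.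

Step 5
Reactants: 8 2,6-bis[4-(benzyloxy)-2,6-dimethoxyphenoxy]-4-methoxy-N-(quinolin-8-yl)benzamide
Product: 9 2-[4-(benzyloxy)-2,6-dimethoxyphenoxy]-6-(4-hydroxy-2,6-dimethoxyphenoxy)-4-methoxy-N-(quinolin-8-yl)benzamide
Conditions: H2 (1 atm), Pd/C, EtOAc–MeOH, rt, stopped near half conversion
Reagents that add atoms: none
Why: Catalytic hydrogenolysis of one of two equivalent, remote aryl benzyl ethers is a statistical desymmetrisation that should give the monophenol as the main product at partial conversion, with unchanged 8 recovered and resubmitted.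

Step 6
Reactants: 9 2-[4-(benzyloxy)-2,6-dimethoxyphenoxy]-6-(4-hydroxy-2,6-dimethoxyphenoxy)-4-methoxy-N-(quinolin-8-yl)benzamide
Product: 10 2-[4-(benzyloxy)-2,6-dimethoxyphenoxy]-6-(3-bromo-4-hydroxy-2,6-dimethoxyphenoxy)-4-methoxy-N-(quinolin-8-yl)benzamide
Conditions: NBS (1.0 equiv), i-Pr2NH (cat.), CH2Cl2, −78 °C
Reagents that add atoms: N-bromosuccinimide, O=C1CCC(=O)N1Br
Why: Amine-catalysed electrophilic aromatic bromination goes ortho to the free phenol (a position also ortho and para to methoxy groups), which should react faster than the benzyl ether flank, the acyl-deactivated ring B and the quinoline.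

Step 7
Reactants: 10 2-[4-(benzyloxy)-2,6-dimethoxyphenoxy]-6-(3-bromo-4-hydroxy-2,6-dimethoxyphenoxy)-4-methoxy-N-(quinolin-8-yl)benzamide
Product: 11 2-[4-(benzyloxy)-2,6-dimethoxyphenoxy]-6-(3-bromo-2,4,6-trimethoxyphenoxy)-4-methoxy-N-(quinolin-8-yl)benzamide
Conditions: MeI, K2CO3, acetone, 50 °C
Reagents that add atoms: iodomethane, CI
Why: Williamson O-methylation caps the ring D phenol so that it cannot compete in the later copper-catalysed etherifications, and the weak base leaves the amide N–H alone.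

Step 8
Reactants: 11 2-[4-(benzyloxy)-2,6-dimethoxyphenoxy]-6-(3-bromo-2,4,6-trimethoxyphenoxy)-4-methoxy-N-(quinolin-8-yl)benzamide; 12 (2,4,6-trimethoxyphenyl)boronic acid
Product: 13 2-[4-(benzyloxy)-2,6-dimethoxyphenoxy]-4-methoxy-6-[(2,2',4,4',6,6'-hexamethoxybiphenyl-3-yl)oxy]-N-(quinolin-8-yl)benzamide
Conditions: Pd(OAc)2 (cat.), SPhos, K3PO4, toluene–H2O, 100 °C; 12 (3 equiv)
Reagents that add atoms: none
Why: Suzuki–Miyaura coupling with a dialkylbiarylphosphine ligand is the established route to tetra-ortho-oxygenated biaryls, the excess of 12 offsets its protodeboronation, and the new axis is not stereogenic because ring H is symmetric.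

Step 9
Reactants: 13 2-[4-(benzyloxy)-2,6-dimethoxyphenoxy]-4-methoxy-6-[(2,2',4,4',6,6'-hexamethoxybiphenyl-3-yl)oxy]-N-(quinolin-8-yl)benzamide
Product: 16 2-[4-(benzyloxy)-2,6-dimethoxyphenoxy]-4-methoxy-6-[(2,2',4,4',6,6'-hexamethoxybiphenyl-3-yl)oxy]benzoic acid, via N-Boc imide 14 (not isolated), via peroxy acid 15 (not isolated)
Conditions: Boc2O, DMAP, MeCN, 60 °C; then LiOH, H2O2, THF–H2O, 0 °C to rt; Na2SO3; aq. HCl
Reagents that add atoms: hydrogen peroxide, OO (oxygen of the acid hydroxyl); di-tert-butyl dicarbonate, CC(C)(C)OC(=O)OC(=O)OC(C)(C)C (its atoms stay only in intermediate 14)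
Why: N-Boc activation twists the amide out of conjugation so that the small alpha-effect nucleophile lithium hydroperoxide cleaves the aroyl–nitrogen bond by acyl substitution (the cleavage used for N-acyl oxazolidinones), and sulfite reduces the peroxy acid to the acid.

Step 10
Reactants: 16 2-[4-(benzyloxy)-2,6-dimethoxyphenoxy]-4-methoxy-6-[(2,2',4,4',6,6'-hexamethoxybiphenyl-3-yl)oxy]benzoic acid
Product: 17 1-[4-(benzyloxy)-2,6-dimethoxyphenoxy]-2-iodo-5-methoxy-3-[(2,2',4,4',6,6'-hexamethoxybiphenyl-3-yl)oxy]benzene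
Conditions: I2, K3PO4, MeCN, 100 °C
Reagents that add atoms: iodine, II
Why: Base-mediated ipso-iododecarboxylation (a transition-metal-free Hunsdiecker-type halodecarboxylation) works best for benzoates flanked by two ortho oxygen substituents, where iodine attacks the carboxylate-bearing carbon and CO2 leaves irreversibly.

Step 11
Reactants: 17 1-[4-(benzyloxy)-2,6-dimethoxyphenoxy]-2-iodo-5-methoxy-3-[(2,2',4,4',6,6'-hexamethoxybiphenyl-3-yl)oxy]benzene; 18 3,5-dimethoxyphenol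
Product: 19 1-[4-(benzyloxy)-2,6-dimethoxyphenoxy]-2-(3,5-dimethoxyphenoxy)-5-methoxy-3-[(2,2',4,4',6,6'-hexamethoxybiphenyl-3-yl)oxy]benzene
Conditions: CuI (cat.), picolinic acid, K3PO4, DMSO, 100 °C; 18 (3 equiv)
Reagents that add atoms: none
Why: Ullmann diaryl ether synthesis with CuI and picolinic acid tolerates di-ortho-substituted aryl iodides, and the small unhindered phenol 18 can be used in excess to outrun hydrodeiodination.

Step 12
Reactants: 19 1-[4-(benzyloxy)-2,6-dimethoxyphenoxy]-2-(3,5-dimethoxyphenoxy)-5-methoxy-3-[(2,2',4,4',6,6'-hexamethoxybiphenyl-3-yl)oxy]benzene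
Product: 20 4-{2-(3,5-dimethoxyphenoxy)-5-methoxy-3-[(2,2',4,4',6,6'-hexamethoxybiphenyl-3-yl)oxy]phenoxy}-3,5-dimethoxyphenol
Conditions: H2 (1 atm), Pd/C, EtOAc–MeOH, rt
Reagents that add atoms: none
Why: Catalytic hydrogenolysis of the single aryl benzyl ether frees the C4 hydroxyl of ring C and touches neither methyl ethers, diaryl ethers nor the biaryl.

Step 13
Reactants: 8 2,6-bis[4-(benzyloxy)-2,6-dimethoxyphenoxy]-4-methoxy-N-(quinolin-8-yl)benzamide
Product: 22 2,6-bis[4-(benzyloxy)-3-bromo-2,6-dimethoxyphenoxy]-4-methoxy-N-(quinolin-8-yl)benzamide, via monobromide 21 (not isolated)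
Conditions: NBS (2.1 equiv), MeCN, 0 °C
Reagents that add atoms: N-bromosuccinimide, O=C1CCC(=O)N1Br
Why: In this electrophilic aromatic bromination C3 of each flank ring is ortho to two alkoxy groups and para to a third, hence far more reactive than ring B or the quinoline, and the first bromine deactivates its own ring against a second.

Step 14
Reactants: 22 2,6-bis[4-(benzyloxy)-3-bromo-2,6-dimethoxyphenoxy]-4-methoxy-N-(quinolin-8-yl)benzamide; 12 (2,4,6-trimethoxyphenyl)boronic acid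
Product: 24 2,6-bis{[6-(benzyloxy)-2,2',4,4',6'-pentamethoxybiphenyl-3-yl]oxy}-4-methoxy-N-(quinolin-8-yl)benzamide, via monoarylated bromide 23 (not isolated)
Conditions: Pd(OAc)2 (cat.), SPhos, K3PO4, toluene–H2O, 100 °C; 12 (6 equiv)
Reagents that add atoms: none
Why: Twofold Suzuki–Miyaura coupling under the conditions of step 8 builds the tetra-ortho-oxygenated biaryls F–J and G–K at once, both axes being non-stereogenic.

Step 15
Reactants: 24 2,6-bis{[6-(benzyloxy)-2,2',4,4',6'-pentamethoxybiphenyl-3-yl]oxy}-4-methoxy-N-(quinolin-8-yl)benzamide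
Product: 27 2,6-bis{[6-(benzyloxy)-2,2',4,4',6'-pentamethoxybiphenyl-3-yl]oxy}-4-methoxybenzoic acid, via N-Boc imide 25 (not isolated), via peroxy acid 26 (not isolated)
Conditions: Boc2O, DMAP, MeCN, 60 °C; then LiOH, H2O2, THF–H2O, 0 °C to rt; Na2SO3; aq. HCl
Reagents that add atoms: hydrogen peroxide, OO (oxygen of the acid hydroxyl); di-tert-butyl dicarbonate, CC(C)(C)OC(=O)OC(=O)OC(C)(C)C (its atoms stay only in intermediate 25)
Why: As in step 9, Boc activation followed by hydroperoxide acyl substitution removes the auxiliary from the twisted imide, and sulfite reduces the peroxy acid to the acid.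

Step 16
Reactants: 27 2,6-bis{[6-(benzyloxy)-2,2',4,4',6'-pentamethoxybiphenyl-3-yl]oxy}-4-methoxybenzoic acid
Product: 28 1,3-bis{[6-(benzyloxy)-2,2',4,4',6'-pentamethoxybiphenyl-3-yl]oxy}-2-iodo-5-methoxybenzene
Conditions: I2, K3PO4, MeCN, 100 °C
Reagents that add atoms: iodine, II
Why: The same ipso-iododecarboxylation as in step 10 replaces the carboxylate between two ortho aryloxy groups by iodine with loss of CO2.

Step 17
Reactants: 20 4-{2-(3,5-dimethoxyphenoxy)-5-methoxy-3-[(2,2',4,4',6,6'-hexamethoxybiphenyl-3-yl)oxy]phenoxy}-3,5-dimethoxyphenol; 28 1,3-bis{[6-(benzyloxy)-2,2',4,4',6'-pentamethoxybiphenyl-3-yl]oxy}-2-iodo-5-methoxybenzene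
Product: 29 bis(benzyl) docosamethyl ether of the target (ring C oxygen of 20 bonded to C2 of the arene of 28)
Conditions: CuI, picolinic acid, K3PO4, DMSO, 110 °C
Reagents that add atoms: none
Why: In this Ullmann diaryl ether synthesis the ring C phenol is unhindered and electron-rich, so its copper phenoxide should displace the iodide of 28 despite the two ortho aryloxy groups.

Step 18
Reactants: 29 bis(benzyl) docosamethyl ether of the target
Product: 31 docosamethyl ether of the target with free C4 hydroxyls on rings F and G, via monobenzyl ether 30 (not isolated)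
Conditions: H2 (1 atm), Pd/C, EtOAc–MeOH, rt
Reagents that add atoms: none
Why: Catalytic hydrogenolysis removes both benzyl groups before the Lewis acid step, so that no benzyl cation is generated among the electron-rich rings.

Step 19
Reactants: 31 docosamethyl ether of the target with free C4 hydroxyls on rings F and G
Product: 32 CNP0294555.0 (target)
Conditions: BBr3 (excess), CH2Cl2, −78 °C to rt; then H2O
Reagents that add atoms: none
Why: Lewis acid ether cleavage with BBr3, the usual way to unmask permethylated phlorotannins, should cleave all 22 aryl methyl ethers while diaryl ether and biaryl bonds stay intact.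

**Compound list**

1 | 4-methoxybenzoyl chloride | COc1ccc(cc1)C(Cl)=O | starting material
2 | 8-aminoquinoline | Nc1cccc2cccnc12 | starting material
3 | 4-methoxy-N-(quinolin-8-yl)benzamide | COc1ccc(cc1)C(=O)Nc1cccc2cccnc12 | intermediate
4 | 2,6-dimethoxy-1,4-benzoquinone | COC1=CC(=O)C=C(OC)C1=O | starting material
5 | 2,6-dimethoxybenzene-1,4-diol | COc1cc(O)cc(OC)c1O | intermediate
6 | 4-(benzyloxy)-2,6-dimethoxyphenol | COc1cc(OCc2ccccc2)cc(OC)c1O | intermediate
7 | 2-[4-(benzyloxy)-2,6-dimethoxyphenoxy]-4-methoxy-N-(quinolin-8-yl)benzamide (formed in the flask in step 4) | COc1ccc(C(=O)Nc2cccc3cccnc23)c(Oc2c(OC)cc(OCc3ccccc3)cc2OC)c1 | intermediate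
8 | 2,6-bis[4-(benzyloxy)-2,6-dimethoxyphenoxy]-4-methoxy-N-(quinolin-8-yl)benzamide | COc1cc(Oc2c(OC)cc(OCc3ccccc3)cc2OC)c(C(=O)Nc2cccc3cccnc23)c(Oc2c(OC)cc(OCc3ccccc3)cc2OC)c1 | intermediate
9 | 2-[4-(benzyloxy)-2,6-dimethoxyphenoxy]-6-(4-hydroxy-2,6-dimethoxyphenoxy)-4-methoxy-N-(quinolin-8-yl)benzamide | COc1cc(Oc2c(OC)cc(O)cc2OC)c(C(=O)Nc2cccc3cccnc23)c(Oc2c(OC)cc(OCc3ccccc3)cc2OC)c1 | intermediate
10 | 2-[4-(benzyloxy)-2,6-dimethoxyphenoxy]-6-(3-bromo-4-hydroxy-2,6-dimethoxyphenoxy)-4-methoxy-N-(quinolin-8-yl)benzamide | COc1cc(Oc2c(OC)c(Br)c(O)cc2OC)c(C(=O)Nc2cccc3cccnc23)c(Oc2c(OC)cc(OCc3ccccc3)cc2OC)c1 | intermediate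
11 | 2-[4-(benzyloxy)-2,6-dimethoxyphenoxy]-6-(3-bromo-2,4,6-trimethoxyphenoxy)-4-methoxy-N-(quinolin-8-yl)benzamide | COc1cc(Oc2c(OC)c(Br)c(OC)cc2OC)c(C(=O)Nc2cccc3cccnc23)c(Oc2c(OC)cc(OCc3ccccc3)cc2OC)c1 | intermediate
12 | (2,4,6-trimethoxyphenyl)boronic acid | COc1cc(OC)c(B(O)O)c(OC)c1 | starting material
13 | 2-[4-(benzyloxy)-2,6-dimethoxyphenoxy]-4-methoxy-6-[(2,2',4,4',6,6'-hexamethoxybiphenyl-3-yl)oxy]-N-(quinolin-8-yl)benzamide | COc1cc(Oc2c(OC)c(-c3c(OC)cc(OC)cc3OC)c(OC)cc2OC)c(C(=O)Nc2cccc3cccnc23)c(Oc2c(OC)cc(OCc3ccccc3)cc2OC)c1 | intermediate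
14 | tert-butyl {2-[4-(benzyloxy)-2,6-dimethoxyphenoxy]-4-methoxy-6-[(2,2',4,4',6,6'-hexamethoxybiphenyl-3-yl)oxy]benzoyl}(quinolin-8-yl)carbamate (formed in the flask in step 9) | COc1cc(Oc2c(OC)c(-c3c(OC)cc(OC)cc3OC)c(OC)cc2OC)c(C(=O)N(C(=O)OC(C)(C)C)c2cccc3cccnc23)c(Oc2c(OC)cc(OCc3ccccc3)cc2OC)c1 | intermediate
15 | 2-[4-(benzyloxy)-2,6-dimethoxyphenoxy]-4-methoxy-6-[(2,2',4,4',6,6'-hexamethoxybiphenyl-3-yl)oxy]benzenecarboperoxoic acid (formed in the flask in step 9) | COc1cc(Oc2c(OC)c(-c3c(OC)cc(OC)cc3OC)c(OC)cc2OC)c(C(=O)OO)c(Oc2c(OC)cc(OCc3ccccc3)cc2OC)c1 | intermediate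
16 | 2-[4-(benzyloxy)-2,6-dimethoxyphenoxy]-4-methoxy-6-[(2,2',4,4',6,6'-hexamethoxybiphenyl-3-yl)oxy]benzoic acid | COc1cc(Oc2c(OC)c(-c3c(OC)cc(OC)cc3OC)c(OC)cc2OC)c(C(=O)O)c(Oc2c(OC)cc(OCc3ccccc3)cc2OC)c1 | intermediate
17 | 1-[4-(benzyloxy)-2,6-dimethoxyphenoxy]-2-iodo-5-methoxy-3-[(2,2',4,4',6,6'-hexamethoxybiphenyl-3-yl)oxy]benzene | COc1cc(Oc2c(OC)c(-c3c(OC)cc(OC)cc3OC)c(OC)cc2OC)c(I)c(Oc2c(OC)cc(OCc3ccccc3)cc2OC)c1 | intermediate
18 | 3,5-dimethoxyphenol | COc1cc(O)cc(OC)c1 | starting material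
19 | 1-[4-(benzyloxy)-2,6-dimethoxyphenoxy]-2-(3,5-dimethoxyphenoxy)-5-methoxy-3-[(2,2',4,4',6,6'-hexamethoxybiphenyl-3-yl)oxy]benzene | COc1cc(Oc2c(OC)c(-c3c(OC)cc(OC)cc3OC)c(OC)cc2OC)c(Oc2cc(OC)cc(OC)c2)c(Oc2c(OC)cc(OCc3ccccc3)cc2OC)c1 | intermediate
20 | 4-{2-(3,5-dimethoxyphenoxy)-5-methoxy-3-[(2,2',4,4',6,6'-hexamethoxybiphenyl-3-yl)oxy]phenoxy}-3,5-dimethoxyphenol | COc1cc(Oc2c(OC)c(-c3c(OC)cc(OC)cc3OC)c(OC)cc2OC)c(Oc2cc(OC)cc(OC)c2)c(Oc2c(OC)cc(O)cc2OC)c1 | intermediate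
21 | 2-[4-(benzyloxy)-3-bromo-2,6-dimethoxyphenoxy]-6-[4-(benzyloxy)-2,6-dimethoxyphenoxy]-4-methoxy-N-(quinolin-8-yl)benzamide (formed in the flask in step 13) | COc1cc(Oc2c(OC)c(Br)c(OCc3ccccc3)cc2OC)c(C(=O)Nc2cccc3cccnc23)c(Oc2c(OC)cc(OCc3ccccc3)cc2OC)c1 | intermediate
22 | 2,6-bis[4-(benzyloxy)-3-bromo-2,6-dimethoxyphenoxy]-4-methoxy-N-(quinolin-8-yl)benzamide | COc1cc(Oc2c(OC)c(Br)c(OCc3ccccc3)cc2OC)c(C(=O)Nc2cccc3cccnc23)c(Oc2c(OC)c(Br)c(OCc3ccccc3)cc2OC)c1 | intermediate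
23 | 2-[4-(benzyloxy)-3-bromo-2,6-dimethoxyphenoxy]-6-{[6-(benzyloxy)-2,2',4,4',6'-pentamethoxybiphenyl-3-yl]oxy}-4-methoxy-N-(quinolin-8-yl)benzamide (formed in the flask in step 14) | COc1cc(Oc2c(OC)c(-c3c(OC)cc(OC)cc3OC)c(OCc3ccccc3)cc2OC)c(C(=O)Nc2cccc3cccnc23)c(Oc2c(OC)c(Br)c(OCc3ccccc3)cc2OC)c1 | intermediate
24 | 2,6-bis{[6-(benzyloxy)-2,2',4,4',6'-pentamethoxybiphenyl-3-yl]oxy}-4-methoxy-N-(quinolin-8-yl)benzamide | COc1cc(Oc2c(OC)c(-c3c(OC)cc(OC)cc3OC)c(OCc3ccccc3)cc2OC)c(C(=O)Nc2cccc3cccnc23)c(Oc2c(OC)c(-c3c(OC)cc(OC)cc3OC)c(OCc3ccccc3)cc2OC)c1 | intermediate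
25 | tert-butyl (2,6-bis{[6-(benzyloxy)-2,2',4,4',6'-pentamethoxybiphenyl-3-yl]oxy}-4-methoxybenzoyl)(quinolin-8-yl)carbamate (formed in the flask in step 15) | COc1cc(Oc2c(OC)c(-c3c(OC)cc(OC)cc3OC)c(OCc3ccccc3)cc2OC)c(C(=O)N(C(=O)OC(C)(C)C)c2cccc3cccnc23)c(Oc2c(OC)c(-c3c(OC)cc(OC)cc3OC)c(OCc3ccccc3)cc2OC)c1 | intermediate
26 | 2,6-bis{[6-(benzyloxy)-2,2',4,4',6'-pentamethoxybiphenyl-3-yl]oxy}-4-methoxybenzenecarboperoxoic acid (formed in the flask in step 15) | COc1cc(Oc2c(OC)c(-c3c(OC)cc(OC)cc3OC)c(OCc3ccccc3)cc2OC)c(C(=O)OO)c(Oc2c(OC)c(-c3c(OC)cc(OC)cc3OC)c(OCc3ccccc3)cc2OC)c1 | intermediate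
27 | 2,6-bis{[6-(benzyloxy)-2,2',4,4',6'-pentamethoxybiphenyl-3-yl]oxy}-4-methoxybenzoic acid | COc1cc(Oc2c(OC)c(-c3c(OC)cc(OC)cc3OC)c(OCc3ccccc3)cc2OC)c(C(=O)O)c(Oc2c(OC)c(-c3c(OC)cc(OC)cc3OC)c(OCc3ccccc3)cc2OC)c1 | intermediate
28 | 1,3-bis{[6-(benzyloxy)-2,2',4,4',6'-pentamethoxybiphenyl-3-yl]oxy}-2-iodo-5-methoxybenzene | COc1cc(Oc2c(OC)c(-c3c(OC)cc(OC)cc3OC)c(OCc3ccccc3)cc2OC)c(I)c(Oc2c(OC)c(-c3c(OC)cc(OC)cc3OC)c(OCc3ccccc3)cc2OC)c1 | intermediate
29 | bis(benzyl) docosamethyl ether of the target: 2-(4-{2-(3,5-dimethoxyphenoxy)-5-methoxy-3-[(2,2',4,4',6,6'-hexamethoxybiphenyl-3-yl)oxy]phenoxy}-3,5-dimethoxyphenoxy)-1,3-bis{[6-(benzyloxy)-2,2',4,4',6'-pentamethoxybiphenyl-3-yl]oxy}-5-methoxybenzene | COc1cc(Oc2c(OC)c(-c3c(OC)cc(OC)cc3OC)c(OC)cc2OC)c(Oc2cc(OC)cc(OC)c2)c(Oc2c(OC)cc(Oc3c(Oc4c(OC)c(-c5c(OC)cc(OC)cc5OC)c(OCc5ccccc5)cc4OC)cc(OC)cc3Oc3c(OC)c(-c4c(OC)cc(OC)cc4OC)c(OCc4ccccc4)cc3OC)cc2OC)c1 | intermediate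
30 | monobenzyl ether: 29 in which the C4 benzyloxy group of ring F is a hydroxyl and that of ring G is unchanged (formed in the flask in step 18) | COc1cc(Oc2c(OC)c(-c3c(OC)cc(OC)cc3OC)c(OC)cc2OC)c(Oc2cc(OC)cc(OC)c2)c(Oc2c(OC)cc(Oc3c(Oc4c(OC)c(-c5c(OC)cc(OC)cc5OC)c(O)cc4OC)cc(OC)cc3Oc3c(OC)c(-c4c(OC)cc(OC)cc4OC)c(OCc4ccccc4)cc3OC)cc2OC)c1 | intermediate
31 | docosamethyl ether of the target with free C4 hydroxyls on rings F and G: 5,5'-{[2-(4-{2-(3,5-dimethoxyphenoxy)-5-methoxy-3-[(2,2',4,4',6,6'-hexamethoxybiphenyl-3-yl)oxy]phenoxy}-3,5-dimethoxyphenoxy)-5-methoxy-1,3-phenylene]bis(oxy)}bis(2',4,4',6,6'-pentamethoxybiphenyl-2-ol) | COc1cc(Oc2c(OC)c(-c3c(OC)cc(OC)cc3OC)c(OC)cc2OC)c(Oc2cc(OC)cc(OC)c2)c(Oc2c(OC)cc(Oc3c(Oc4c(OC)c(-c5c(OC)cc(OC)cc5OC)c(O)cc4OC)cc(OC)cc3Oc3c(OC)c(-c4c(OC)cc(OC)cc4OC)c(O)cc3OC)cc2OC)c1 | intermediate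
32 | CNP0294555.0: ring B bearing the 3,5-dihydroxyphenoxy ring A on C1, ring D (2,4,6-trihydroxy-3-(2,4,6-trihydroxyphenyl)phenoxy) on C6, a hydroxyl on C4 and on C2 the 2,6-dihydroxy-1,4-phenylenedioxy ring C, whose other oxygen is bound to C1 of ring E (hydroxyl on C4, rings F and G of the ring D type on C2 and C6) | Oc1cc(O)cc(Oc2c(Oc3c(O)cc(Oc4c(Oc5c(O)cc(O)c(-c6c(O)cc(O)cc6O)c5O)cc(O)cc4Oc4c(O)cc(O)c(-c5c(O)cc(O)cc5O)c4O)cc3O)cc(O)cc2Oc2c(O)cc(O)c(-c3c(O)cc(O)cc3O)c2O)c1 | target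

**Step count and risks**

Total step count: 19. Longest linear sequence: 14 steps (4 → 5 → 6 → 8 → 9 → 10 → 11 → 13 → 16 → 17 → 19 → 20 → 29 → 31 → 32); steps 13 to 16 run in parallel from the shared intermediate 8.

Steps most likely to fail:

1. Step 17, the union of 20 and 28. Copper insertion into the carbon–iodine bond of 28 is slowed by the two ortho aryloxy groups, so hydrodeiodination and oxidative loss of the phenol may outrun C–O bond formation between two large partners used in near-equal amounts. The fallback reverses the roles: the hindered ring E becomes the oxygen nucleophile and the unhindered ring C the aryl donor in an oxidative Chan–Lam coupling. It sets out from 28 and 20. Iodide 28 is hydroxylated (Pd2(dba)3, t-BuXPhos, KOH, dioxane–H2O, 100 °C) to 2,6-bis{[6-(benzyloxy)-2,2',4,4',6'-pentamethoxybiphenyl-3-yl]oxy}-4-methoxyphenol F1. Phenol 20 is converted with Tf2O and pyridine into the ring C aryl triflate F2, and Miyaura borylation (B2pin2, Pd(dppf)Cl2, KOAc, dioxane, 90 °C) turns this into the ring C pinacol boronate F3. Chan–Lam coupling of F1 with F3 (Cu(OAc)2, pyridine, B(OH)3, 4 Å molecular sieves, MeCN, air, 60 °C) should come back to the route at 29, the bridging oxygen now stemming from ring E.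

2. Step 4, the double C–H aryloxylation. Copper and air may oxidise the electron-rich phenol 6 (to a quinone with loss of the benzyl group, or to oligomers) faster than its di-ortho-substituted phenoxide is transferred, and the second etherification may stall at the monoether stage. The fallback forms the same two C–O bonds of ring B by ionic, two-directional nucleophilic aromatic substitution instead of C–H activation. It sets out from 6 (and later 2). Bought 2,6-difluoro-4-methoxybenzaldehyde (COc1cc(F)c(C=O)c(F)c1) is substituted twice by 6 (Cs2CO3, DMSO, 110 °C), the ortho formyl group activating both fluorides, to give 2,6-bis[4-(benzyloxy)-2,6-dimethoxyphenoxy]-4-methoxybenzaldehyde F4. Pinnick oxidation (NaClO2, NaH2PO4, 2-methylbut-2-ene, t-BuOH–H2O) gives 2,6-bis[4-(benzyloxy)-2,6-dimethoxyphenoxy]-4-methoxybenzoic acid F5. (COCl)2 with catalytic DMF gives 2,6-bis[4-(benzyloxy)-2,6-dimethoxyphenoxy]-4-methoxybenzoyl chloride F6, which acylates 2 (Et3N, CH2Cl2) and so comes back to the route at 8.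

3. Step 10, the iododecarboxylation. Electrophilic iodination of the free, strongly activated C–H positions of rings C, D and H, or protodecarboxylation, may compete with ipso attack of iodine at the carboxylate carbon. The fallback uses no electrophilic halogen: the former amide carbon is exchanged for a hydroxyl at the aldehyde oxidation level, and the polarity of the ring A etherification is inverted. It sets out from 16. LiAlH4 in THF gives {2-[4-(benzyloxy)-2,6-dimethoxyphenoxy]-4-methoxy-6-[(2,2',4,4',6,6'-hexamethoxybiphenyl-3-yl)oxy]phenyl}methanol F7, and MnO2 in CH2Cl2 gives the corresponding benzaldehyde F8. Baeyer–Villiger (Dakin-type) oxidation with mCPBA and NaHCO3 gives the aryl formate F9, and K2CO3 in MeOH gives 2-[4-(benzyloxy)-2,6-dimethoxyphenoxy]-4-methoxy-6-[(2,2',4,4',6,6'-hexamethoxybiphenyl-3-yl)oxy]phenol F10. Ullmann coupling of F10 with bought 1-iodo-3,5-dimethoxybenzene (COc1cc(I)cc(OC)c1; CuI, picolinic acid, K3PO4, DMSO, 100 °C), now with the hindered partner as the phenol, comes back to the route at 19.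

Further compounds

F1 | step 17 | 2,6-bis{[6-(benzyloxy)-2,2',4,4',6'-pentamethoxybiphenyl-3-yl]oxy}-4-methoxyphenol | COc1cc(Oc2c(OC)c(-c3c(OC)cc(OC)cc3OC)c(OCc3ccccc3)cc2OC)c(O)c(Oc2c(OC)c(-c3c(OC)cc(OC)cc3OC)c(OCc3ccccc3)cc2OC)c1
F2 | step 17 | 4-{2-(3,5-dimethoxyphenoxy)-5-methoxy-3-[(2,2',4,4',6,6'-hexamethoxybiphenyl-3-yl)oxy]phenoxy}-3,5-dimethoxyphenyl trifluoromethanesulfonate | COc1cc(Oc2c(OC)c(-c3c(OC)cc(OC)cc3OC)c(OC)cc2OC)c(Oc2cc(OC)cc(OC)c2)c(Oc2c(OC)cc(OS(=O)(=O)C(F)(F)F)cc2OC)c1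
F3 | step 17 | 2-(4-{2-(3,5-dimethoxyphenoxy)-5-methoxy-3-[(2,2',4,4',6,6'-hexamethoxybiphenyl-3-yl)oxy]phenoxy}-3,5-dimethoxyphenyl)-4,4,5,5-tetramethyl-1,3,2-dioxaborolane | COc1cc(Oc2c(OC)c(-c3c(OC)cc(OC)cc3OC)c(OC)cc2OC)c(Oc2cc(OC)cc(OC)c2)c(Oc2c(OC)cc(B3OC(C)(C)C(C)(C)O3)cc2OC)c1
F4 | step 4 | 2,6-bis[4-(benzyloxy)-2,6-dimethoxyphenoxy]-4-methoxybenzaldehyde | COc1cc(Oc2c(OC)cc(OCc3ccccc3)cc2OC)c(C=O)c(Oc2c(OC)cc(OCc3ccccc3)cc2OC)c1
F5 | step 4 | 2,6-bis[4-(benzyloxy)-2,6-dimethoxyphenoxy]-4-methoxybenzoic acid | COc1cc(Oc2c(OC)cc(OCc3ccccc3)cc2OC)c(C(=O)O)c(Oc2c(OC)cc(OCc3ccccc3)cc2OC)c1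
F6 | step 4 | 2,6-bis[4-(benzyloxy)-2,6-dimethoxyphenoxy]-4-methoxybenzoyl chloride | COc1cc(Oc2c(OC)cc(OCc3ccccc3)cc2OC)c(C(Cl)=O)c(Oc2c(OC)cc(OCc3ccccc3)cc2OC)c1
F7 | step 10 | {2-[4-(benzyloxy)-2,6-dimethoxyphenoxy]-4-methoxy-6-[(2,2',4,4',6,6'-hexamethoxybiphenyl-3-yl)oxy]phenyl}methanol | COc1cc(Oc2c(OC)c(-c3c(OC)cc(OC)cc3OC)c(OC)cc2OC)c(CO)c(Oc2c(OC)cc(OCc3ccccc3)cc2OC)c1
F8 | step 10 | 2-[4-(benzyloxy)-2,6-dimethoxyphenoxy]-4-methoxy-6-[(2,2',4,4',6,6'-hexamethoxybiphenyl-3-yl)oxy]benzaldehyde | COc1cc(Oc2c(OC)c(-c3c(OC)cc(OC)cc3OC)c(OC)cc2OC)c(C=O)c(Oc2c(OC)cc(OCc3ccccc3)cc2OC)c1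
F9 | step 10 | 2-[4-(benzyloxy)-2,6-dimethoxyphenoxy]-4-methoxy-6-[(2,2',4,4',6,6'-hexamethoxybiphenyl-3-yl)oxy]phenyl formate | COc1cc(Oc2c(OC)c(-c3c(OC)cc(OC)cc3OC)c(OC)cc2OC)c(OC=O)c(Oc2c(OC)cc(OCc3ccccc3)cc2OC)c1
F10 | step 10 | 2-[4-(benzyloxy)-2,6-dimethoxyphenoxy]-4-methoxy-6-[(2,2',4,4',6,6'-hexamethoxybiphenyl-3-yl)oxy]phenol | COc1cc(Oc2c(OC)c(-c3c(OC)cc(OC)cc3OC)c(OC)cc2OC)c(O)c(Oc2c(OC)cc(OCc3ccccc3)cc2OC)c1
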